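**Assumption and convention:** cembrane numbering is used (C1 = lactone β-carbon, C2, C3/C4 = epoxide with C18 methyl on C4, C7 and C13 = acetoxy carbons, C8 = exo-methylene carbon with C19, C12 = C-methyl carbon with C20, C14 = lactone O-carbon, C15/C17 = α-methylene unit, C16 = lactone carbonyl); the target is then (1S,3R,4R,7S,12S,13R,14R). Compounds 1 and 8 are taken as catalogue chemicals.

## Retrosynthetic overview

1. Target ⇐ catalyst-controlled ketone/KHSO5 epoxidation of the E-C3=C4 alkene of macrocyclic diacetate 21 (epoxide formed last); 21 ⇐ bis-acetylation of diol 20.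
2. 14-Membered ring (second ring) ⇐ Nozaki–Hiyama–Kishi closure of C7–C8 in seco iodo-aldehyde 19, which also creates the C7 carbinol and the C8 exo-methylene.
3. cis-α-Methylene-γ-butyrolactone (first ring, C14–C1 bond) ⇐ new chiral phosphoric acid-catalysed allylboration/lactonisation of α-hydroxy aldehyde 7 (C8–C14) with allylboronate 15 (C1–C7, C15–C17).
4. 7 ⇐ one-flask organocatalytic transfer hydrogenation (C12) and α-aminoxylation (C13) of achiral enal 4, made from hept-6-yn-2-one.
5. 15 ⇐ carboalumination/oxirane opening of a pentynyl silyl ether, vinylalumination with methyl propiolate, copper-catalysed borylation.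

## Route

**Step 1**
Reactants: 1 hept-6-yn-2-one
Product: 2 6-iodohept-6-en-2-one
Conditions: NaI, Me3SiCl, H2O (0.5 equiv), MeCN, rt
Reagents that add atoms: sodium iodide [Na+].[I-]
Why: Markovnikov hydroiodination of the terminal alkyne by HI made in situ gives the 2-iodo-1-alkene needed for the later Nozaki–Hiyama–Kishi closure; the ketone is inert.

**Step 2**
Reactants: 2 6-iodohept-6-en-2-one
Product: 4 7-iodo-3-methylocta-2,7-dienal (E/Z mixture), via N-cyclohexyl 1-azadiene 3 (not isolated)
Conditions: diethyl [2-(cyclohexylamino)vinyl]phosphonate, NaH, THF, 0 °C to rt; then aq. oxalic acid, toluene, rt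
Reagents that add atoms: diethyl [2-(cyclohexylamino)vinyl]phosphonate CCOP(=O)(OCC)/C=C/NC1CCCCC1; water O
Why: Horner–Wadsworth–Emmons formyl-olefination of the methyl ketone and hydrolysis of the unsaturated imine give the β-methyl enal; the E/Z mixture is acceptable because step 3 is stereoconvergent.

**Step 3**
Reactants: 4 7-iodo-3-methylocta-2,7-dienal
Product: 7 (2R,3S)-2-hydroxy-7-iodo-3-methyloct-7-enal, via saturated aldehyde 5 (not isolated), via α-anilinooxy aldehyde 6 (not isolated)
Conditions: morpholinium (S)-3,3′-bis(2,4,6-triisopropylphenyl)-1,1′-binaphthyl-2,2′-diyl phosphate (20 mol%), diethyl 2,6-dimethyl-1,4-dihydropyridine-3,5-dicarboxylate (Hantzsch ester), dioxane, 50 °C; then L-proline (20 mol%), PhNO, DMSO, 0 °C; then Zn, AcOH, THF, 0 °C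
Reagents that add atoms: nitrosobenzene O=Nc1ccccc1
Why: iminium-ion transfer hydrogenation with a chiral phosphate counteranion sets C12 (S) from either enal isomer, proline enamine α-aminoxylation sets C13 (R) under catalyst control, and reductive N–O cleavage frees the hydroxyl. The (S)-salt is chosen by analogy with citral giving (R)-citronellal with the (R)-salt; the antipode is used if the sign proves opposite. Compound 7 is kept as its crude hemiacetal dimer and used directly.

**Step 4**
Reactants: 8 tert-butyldimethyl(pent-4-yn-1-yloxy)silane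
Product: 11 (E)-7-[(tert-butyldimethylsilyl)oxy]-4-methylhept-3-en-1-ol, via alkenyldimethylalane 9 (not isolated), via lithium butylalanate 10 (not isolated)
Conditions: AlMe3, Cp2ZrCl2 (25 mol%), CH2Cl2, 0 °C to rt; then n-BuLi, THF, −78 °C; then oxirane, −78 to 0 °C; aq. work-up
Reagents that add atoms: trimethylaluminium C[Al](C)C; oxirane C1CO1
Why: Negishi zirconium-catalysed syn-carboalumination fixes the E-trisubstituted C3=C4 alkene, and the derived alanate opens oxirane with retention at C3 to add C2 and C1.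

**Step 5**
Reactants: 11 (E)-7-[(tert-butyldimethylsilyl)oxy]-4-methylhept-3-en-1-ol
Product: 12 (E)-7-[(tert-butyldimethylsilyl)oxy]-4-methylhept-3-enal
Conditions: Dess–Martin periodinane, pyridine, CH2Cl2, 0 °C; used crude at once
Reagents that add atoms: none
Why: Dess–Martin oxidation under buffered, non-basic conditions gives the β,γ-unsaturated aldehyde without migration of the alkene into conjugation.

**Step 6**
Reactants: 12 (E)-7-[(tert-butyldimethylsilyl)oxy]-4-methylhept-3-enal
Product: 14 methyl (5E)-3-acetoxy-9-[(tert-butyldimethylsilyl)oxy]-6-methyl-2-methylidenenon-5-enoate (racemic), via aluminium alkoxide 13 (not isolated)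
Conditions: methyl propiolate, iBu2AlH, N-methylmorpholine N-oxide, THF, 0 °C; then 12, 0 °C to rt; then Ac2O, pyridine, 4-(dimethylamino)pyridine, −20 °C to rt
Reagents that add atoms: methyl propiolate C#CC(=O)OC; acetic anhydride CC(=O)OC(C)=O
Why: vinylalumination (1,2-addition of the α-aluminoacrylate from hydroalumination of methyl propiolate) gives the Morita–Baylis–Hillman-type adduct faster than the aldehyde can isomerise, and the aluminium alkoxide is acetylated in the same flask; the racemic carbinol centre is erased in step 7.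

**Step 7**
Reactants: 14 methyl (5E)-3-acetoxy-9-[(tert-butyldimethylsilyl)oxy]-6-methyl-2-methylidenenon-5-enoate
Product: 15 methyl (2E,5E)-9-[(tert-butyldimethylsilyl)oxy]-6-methyl-2-[(4,4,5,5-tetramethyl-1,3,2-dioxaborolan-2-yl)methyl]nona-2,5-dienoate
Conditions: B2pin2, CuCl (10 mol%), LiCl, KOAc, DMF, rt
Reagents that add atoms: bis(pinacolato)diboron CC1(C)OB(OC1(C)C)B1OC(C)(C)C(C)(C)O1
Why: copper-catalysed SN2′ borylation of the allylic acetate gives the trisubstituted allylboronate with the C2 chain cis to CH2B and trans to the ester.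

**Step 8**
Reactants: 7 (2R,3S)-2-hydroxy-7-iodo-3-methyloct-7-enal; 15 methyl (2E,5E)-9-[(tert-butyldimethylsilyl)oxy]-6-methyl-2-[(pinacolboryl)methyl]nona-2,5-dienoate
Product: 18 (4S,5R)-5-[(1R,2S)-1-hydroxy-6-iodo-2-methylhept-6-en-1-yl]-4-[(E)-6-hydroxy-3-methylhex-2-en-1-yl]-3-methylidenedihydrofuran-2(3H)-one, via borate adduct 16 (not isolated), via silyl lactone 17 (not isolated)
Conditions: (R)-3,3′-bis(2,4,6-triisopropylphenyl)-1,1′-binaphthyl-2,2′-diyl hydrogen phosphate (10 mol%), 4 Å molecular sieves, toluene, 0 °C to rt; then (±)-camphor-10-sulfonic acid (cat.), MeOH, rt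
Reagents that add atoms: none
Why: Proposed new method: a chiral phosphoric acid-catalysed, hydroxyl-directed 2-(methoxycarbonyl)allylboration–lactonisation in which boronate 15 and the aldehyde react through the usual six-membered chair with the acid proton on a boronate oxygen; the γ-chain of 15 (cis to CH2B) sits axial and gives the 3,4-syn adduct that closes to the cis-lactone (C1 S), while the free C13 hydroxyl hydrogen-bonds to the phosphoryl oxygen and is held syn to the carbonyl so that C1 adds anti to the C12 chain (13,14-syn, C14 R, a metal-free "chelate" that overturns the usual Cornforth preference) on the same Re face that the (R)-acid favours; the closest known reaction types are the phosphoric acid-catalysed allyl- and crotylboration of aldehydes with pinacol boronates and the thermal or Brønsted acid-promoted 2-(alkoxycarbonyl)allylboration giving cis-α-methylene-γ-butyrolactones, neither of which has been shown with a γ-substituted ester-bearing boronate under chiral acid control or with an unprotected α-hydroxy aldehyde; acidic methanol then completes lactonisation through the C14 oxygen and removes the silyl group.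

**Step 9**
Reactants: 18 lactone diol
Product: 19 (4S,5R)-5-[(1R,2S)-1-hydroxy-6-iodo-2-methylhept-6-en-1-yl]-4-[(E)-3-methyl-6-oxohex-2-en-1-yl]-3-methylidenedihydrofuran-2(3H)-one
Conditions: PhI(OAc)2, 2,2,6,6-tetramethylpiperidin-1-oxyl (10 mol%), CH2Cl2, rt
Reagents that add atoms: none
Why: oxoammonium (TEMPO) oxidation is selective for the primary C7 alcohol over the hindered secondary C13 alcohol and leaves the alkenes and the alkenyl iodide untouched.

**Step 10**
Reactants: 19 seco iodo-aldehyde
Product: 20 (1S,3E,7S,12S,13R,14R)-7,13-dihydroxycembra-3,8(19),15(17)-trien-16,14-olide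
Conditions: CrCl2 (8 equiv), NiCl2 (0.1 equiv), (R)-N-[2-(4-isopropyl-4,5-dihydrooxazol-2-yl)-6-methylphenyl]methanesulfonamide, Et3N, THF, 2 mM, rt; aq. work-up
Reagents that add atoms: none
Why: Nozaki–Hiyama–Kishi reaction: nickel activates the alkenyl iodide, chromium carries the alkenyl group onto the aldehyde only (lactone, free hydroxyl and alkenes tolerated) at high dilution to close the 14-membered ring, and C7 is set as S by the chiral sulfonamide ligand on chromium acting within the macrocyclic transition state (ligand enantiomer to be matched by experiment).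

**Step 11**
Reactants: 20 macrocyclic diol
Product: 21 (1S,3E,7S,12S,13R,14R)-7,13-diacetoxycembra-3,8(19),15(17)-trien-16,14-olide
Conditions: Ac2O, 4-(dimethylamino)pyridine, pyridine, CH2Cl2, rt
Reagents that add atoms: acetic anhydride CC(=O)OC(C)=O
Why: nucleophile-catalysed acylation esterifies both secondary hydroxyls without touching a stereocentre.

**Step 12**
Reactants: 21 macrocyclic diacetate
Product: 22 (1S,3R,4R,7S,12S,13R,14R)-7,13-diacetoxy-3,4-epoxycembra-8(19),15(17)-dien-16,14-olide (CNP0323853.2)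
Conditions: 1,2:4,5-di-O-isopropylidene-β-D-erythro-2,3-hexodiulo-2,6-pyranose (30 mol%), KHSO5 (as Oxone), K2CO3, Bu4NHSO4, MeCN/CH2(OMe)2/aq. Na2B4O7 buffer (pH about 10.5), 0 °C
Reagents that add atoms: potassium peroxymonosulfate [K+].[O-]S(=O)(=O)OO
Why: Shi epoxidation: the chiral dioxirane attacks only the electron-rich trisubstituted C3=C4 alkene (the allylic-acetate 1,1-disubstituted alkene and the α-methylene lactone are much slower) through the spiro transition state that gives the (3R,4R) epoxide from an E-trisubstituted alkene.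

## Compound list

1 | hept-6-yn-2-one | CC(=O)CCCC#C | starting material
2 | 6-iodohept-6-en-2-one | CC(=O)CCCC(I)=C | intermediate
3 | N-cyclohexyl-7-iodo-3-methylocta-2,7-dien-1-imine (2E shown, E/Z mixture) | C=C(I)CCC/C(C)=C/C=NC1CCCCC1 | intermediate (not isolated)
4 | 7-iodo-3-methylocta-2,7-dienal (2E shown, E/Z mixture) | C=C(I)CCC/C(C)=C/C=O | intermediate
5 | (3S)-7-iodo-3-methyloct-7-enal | C=C(I)CCC[C@H](C)CC=O | intermediate (not isolated)
6 | (2R,3S)-7-iodo-3-methyl-2-[(phenylamino)oxy]oct-7-enal | C=C(I)CCC[C@H](C)[C@@H](ONc1ccccc1)C=O | intermediate (not isolated)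
7 | (2R,3S)-2-hydroxy-7-iodo-3-methyloct-7-enal | C=C(I)CCC[C@H](C)[C@@H](O)C=O | intermediate
8 | tert-butyldimethyl(pent-4-yn-1-yloxy)silane | C#CCCCO[Si](C)(C)C(C)(C)C | starting material
9 | (E)-{5-[(tert-butyldimethylsilyl)oxy]-2-methylpent-1-en-1-yl}dimethylalumane | C[Al](C)/C=C(\C)CCCO[Si](C)(C)C(C)(C)C | intermediate (not isolated)
10 | lithium butyl{(E)-5-[(tert-butyldimethylsilyl)oxy]-2-methylpent-1-en-1-yl}dimethylalanate | [Li+].CCCC[Al-](C)(C)/C=C(\C)CCCO[Si](C)(C)C(C)(C)C | intermediate (not isolated)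
11 | (E)-7-[(tert-butyldimethylsilyl)oxy]-4-methylhept-3-en-1-ol | OCC/C=C(\C)CCCO[Si](C)(C)C(C)(C)C | intermediate
12 | (E)-7-[(tert-butyldimethylsilyl)oxy]-4-methylhept-3-enal | O=CC/C=C(\C)CCCO[Si](C)(C)C(C)(C)C | intermediate
13 | diisobutylaluminium alkoxide of methyl (5E)-9-[(tert-butyldimethylsilyl)oxy]-3-hydroxy-6-methyl-2-methylidenenon-5-enoate (racemic) | COC(=O)C(=C)C(O[Al](CC(C)C)CC(C)C)C/C=C(\C)CCCO[Si](C)(C)C(C)(C)C | intermediate (not isolated)
14 | methyl (5E)-3-acetoxy-9-[(tert-butyldimethylsilyl)oxy]-6-methyl-2-methylidenenon-5-enoate (racemic) | COC(=O)C(=C)C(OC(C)=O)C/C=C(\C)CCCO[Si](C)(C)C(C)(C)C | intermediate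
15 | methyl (2E,5E)-9-[(tert-butyldimethylsilyl)oxy]-6-methyl-2-[(4,4,5,5-tetramethyl-1,3,2-dioxaborolan-2-yl)methyl]nona-2,5-dienoate | COC(=O)/C(CB1OC(C)(C)C(C)(C)O1)=C/C/C=C(\C)CCCO[Si](C)(C)C(C)(C)C | intermediate
16 | methyl (3S,4R,5R,6S)-3-{(E)-6-[(tert-butyldimethylsilyl)oxy]-3-methylhex-2-en-1-yl}-5-hydroxy-10-iodo-6-methyl-2-methylidene-4-[(4,4,5,5-tetramethyl-1,3,2-dioxaborolan-2-yl)oxy]undec-10-enoate | C=C(I)CCC[C@H](C)[C@@H](O)[C@H](OB1OC(C)(C)C(C)(C)O1)[C@@H](C/C=C(\C)CCCO[Si](C)(C)C(C)(C)C)C(=C)C(=O)OC | intermediate (not isolated)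
17 | (4S,5R)-4-{(E)-6-[(tert-butyldimethylsilyl)oxy]-3-methylhex-2-en-1-yl}-5-[(1R,2S)-1-hydroxy-6-iodo-2-methylhept-6-en-1-yl]-3-methylidenedihydrofuran-2(3H)-one | C=C(I)CCC[C@H](C)[C@@H](O)[C@@H]1OC(=O)C(=C)[C@@H]1C/C=C(\C)CCCO[Si](C)(C)C(C)(C)C | intermediate (not isolated)
18 | (4S,5R)-5-[(1R,2S)-1-hydroxy-6-iodo-2-methylhept-6-en-1-yl]-4-[(E)-6-hydroxy-3-methylhex-2-en-1-yl]-3-methylidenedihydrofuran-2(3H)-one | C=C(I)CCC[C@H](C)[C@@H](O)[C@@H]1OC(=O)C(=C)[C@@H]1C/C=C(\C)CCCO | intermediate
19 | (4S,5R)-5-[(1R,2S)-1-hydroxy-6-iodo-2-methylhept-6-en-1-yl]-4-[(E)-3-methyl-6-oxohex-2-en-1-yl]-3-methylidenedihydrofuran-2(3H)-one | C=C(I)CCC[C@H](C)[C@@H](O)[C@@H]1OC(=O)C(=C)[C@@H]1C/C=C(\C)CCC=O | intermediate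
20 | (1S,3E,7S,12S,13R,14R)-7,13-dihydroxycembra-3,8(19),15(17)-trien-16,14-olide | C=C1CCC[C@H](C)[C@@H](O)[C@@H]2OC(=O)C(=C)[C@@H]2C/C=C(\C)CC[C@@H]1O | intermediate
21 | (1S,3E,7S,12S,13R,14R)-7,13-diacetoxycembra-3,8(19),15(17)-trien-16,14-olide | C=C1CCC[C@H](C)[C@@H](OC(C)=O)[C@@H]2OC(=O)C(=C)[C@@H]2C/C=C(\C)CC[C@@H]1OC(C)=O | intermediate
22 | (1S,3R,4R,7S,12S,13R,14R)-7,13-diacetoxy-3,4-epoxycembra-8(19),15(17)-dien-16,14-olide (CNP0323853.2) | C=C1CCC[C@H](C)[C@@H](OC(C)=O)[C@@H]2OC(=O)C(=C)[C@@H]2C[C@H]2O[C@]2(C)CC[C@@H]1OC(C)=O | target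

## Step count

Total step count: 12. Longest linear sequence: 9 steps (8 to 22, steps 4 to 12); the other branch (1 to 7) is 3 steps.

## Steps most likely to fail, with fallbacks

**Step 8 (the proposed new allylboration).** The ester-bearing boronate may be too sluggish under a chiral phosphoric acid, the Cornforth (13,14-anti) mode may compete, and aldehyde 7 is fragile. The fallback uses the known indium-mediated aqueous Barbier allylation, which is chelation-controlled by a free α-hydroxyl and gives the syn,syn cis-lactone. It sets out from acetate 14 and aldehyde 7. MgBr2·OEt2 in THF converts 14 by SN2′ displacement into methyl (2Z,5E)-2-(bromomethyl)-9-[(tert-butyldimethylsilyl)oxy]-6-methylnona-2,5-dienoate F1. F1 and 7 are stirred with indium powder in THF/H2O at rt to give methyl (3S,4R,5R,6S)-3-{(E)-6-[(tert-butyldimethylsilyl)oxy]-3-methylhex-2-en-1-yl}-4,5-dihydroxy-10-iodo-6-methyl-2-methylideneundec-10-enoate F2. Camphorsulfonic acid in MeOH then closes the lactone (17) and removes the silyl group, and the route is rejoined at 18.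

**Step 10 (macrocyclisation and C7 configuration).** Ligand control may be overridden by the ring conformation, giving the C7 epimer. The fallback moves stereocontrol from C–C bond formation to a catalyst-controlled ketone reduction. It sets out from the epimer mixture of 20, whose unwanted component is (1S,3E,7R,12S,13R,14R)-7,13-dihydroxycembra-3,8(19),15(17)-trien-16,14-olide F3. MnO2 in CH2Cl2 oxidises only the allylic C7 alcohol to (1S,3E,12S,13R,14R)-13-hydroxy-7-oxocembra-3,8(19),15(17)-trien-16,14-olide F4. Corey–Bakshi–Shibata reduction with (R)-2-methyl-CBS-oxazaborolidine and catecholborane in toluene at −78 °C (alkenyl as the large group) then gives the 7S alcohol, rejoining at 20.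

**Step 12 (face selectivity of the epoxidation on the macrocycle).** If the ring shields the face the ketone catalyst needs, the wrong epoxide forms. The fallback is a two-step halohydrin route that delivers oxygen to the face opposite to the one a direct oxidant prefers. It sets out from 21. N-Bromosuccinimide in THF/H2O at 0 °C reacts only at the trisubstituted alkene (bromonium on the exposed face, water at C4 from the other) to give (1S,3S,4R,7S,12S,13R,14R)-7,13-diacetoxy-3-bromo-4-hydroxycembra-8(19),15(17)-dien-16,14-olide F5. Cs2CO3 in MeCN closes it with inversion at C3 to the (3R,4R) epoxide, arriving at 22. If the ring instead exposes the correct face, the Shi conditions are matched and no fallback is needed.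

## Further compounds

F1 | step 8 | methyl (2Z,5E)-2-(bromomethyl)-9-[(tert-butyldimethylsilyl)oxy]-6-methylnona-2,5-dienoate | COC(=O)/C(CBr)=C/C/C=C(\C)CCCO[Si](C)(C)C(C)(C)C
F2 | step 8 | methyl (3S,4R,5R,6S)-3-{(E)-6-[(tert-butyldimethylsilyl)oxy]-3-methylhex-2-en-1-yl}-4,5-dihydroxy-10-iodo-6-methyl-2-methylideneundec-10-enoate | C=C(I)CCC[C@H](C)[C@@H](O)[C@H](O)[C@@H](C/C=C(\C)CCCO[Si](C)(C)C(C)(C)C)C(=C)C(=O)OC
F3 | step 10 | (1S,3E,7R,12S,13R,14R)-7,13-dihydroxycembra-3,8(19),15(17)-trien-16,14-olide | C=C1CCC[C@H](C)[C@@H](O)[C@@H]2OC(=O)C(=C)[C@@H]2C/C=C(\C)CC[C@H]1O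
F4 | step 10 | (1S,3E,12S,13R,14R)-13-hydroxy-7-oxocembra-3,8(19),15(17)-trien-16,14-olide | C=C1CCC[C@H](C)[C@@H](O)[C@@H]2OC(=O)C(=C)[C@@H]2C/C=C(\C)CCC1=O
F5 | step 12 | (1S,3S,4R,7S,12S,13R,14R)-7,13-diacetoxy-3-bromo-4-hydroxycembra-8(19),15(17)-dien-16,14-olide | C=C1CCC[C@H](C)[C@@H](OC(C)=O)[C@@H]2OC(=O)C(=C)[C@@H]2C[C@H](Br)[C@](C)(O)CC[C@@H]1OC(C)=O
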